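**Retrosynthetic overview**

- The route rests on C4 of the chromen-4-one: a lone carbonyl carbon held between C4a of ring A and C3, the carbon that carries ring B. C4 is taken from carbon monoxide.
- Ring C is opened at O1–C2 and C2=C3 (C2 from DMF dimethyl acetal). The 5-OH is traced back to a methyl ether that is cleaved last through its chelate with the C4 carbonyl. This leaves a 2-hydroxydeoxybenzoin.
- Key disconnection: C4a–C4 and C4–C3 of the deoxybenzoin are cut to give a ring A aryl iodide, CO and a ring B benzylzinc chloride, joined by zerovalent palladium.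
- The ring A iodide comes from symmetric 3,5-dimethoxyphenol by two directed lithiations: prenyl between the two OMe groups (as the silyl ether), then iodine between OMOM and OMe. The zinc reagent comes from 2,4,5-trimethoxybenzyl alcohol.
- Ring order: rings A and B are bought as benzenes; ring C (the pyranone) is the only ring formed, after the key step.

Key step: step 8

Assumption: the target is achiral (the prenyl olefin carries two identical methyl groups), so no stereodescriptor is needed; benzylzinc chloride 13 is handled as a titrated THF solution of its LiCl complex.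

**Route**

Step 1
Reactants: 1 3,5-dimethoxyphenol
Product: 2 (3,5-dimethoxyphenoxy)tri(propan-2-yl)silane
Conditions: TIPSCl, imidazole, DMF, 0 °C → rt
Reagents that add atoms: triisopropylsilyl chloride, CC(C)[Si](Cl)(C(C)C)C(C)C
Why: Silylation of a phenol with a silyl chloride and imidazole is routine, and the bulky, weakly coordinating OTIPS group removes the acidic OH without directing the next lithiation.

Step 2
Reactants: 2 (3,5-dimethoxyphenoxy)tri(propan-2-yl)silane; 3 prenyl bromide (1-bromo-3-methylbut-2-ene)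
Product: 6 [3,5-dimethoxy-4-(3-methylbut-2-en-1-yl)phenoxy]tri(propan-2-yl)silane, via aryllithium 4 (not isolated), via arylcopper 5 (not isolated)
Conditions: n-BuLi, THF, 0 °C → rt; CuBr·SMe2, −78 → −40 °C; then 3, −78 °C → rt
Reagents that add atoms: none
Why: Directed ortho-metalation should take the C–H flanked by the two methoxy groups (the site next to the hindered OTIPS is not competitive), and the derived arylcopper alkylates prenyl bromide at its primary carbon (SN2 over SN2′) in a standard lithiation–copper prenylation.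

Step 3
Reactants: 6 [3,5-dimethoxy-4-(3-methylbut-2-en-1-yl)phenoxy]tri(propan-2-yl)silane
Product: 7 3,5-dimethoxy-4-(3-methylbut-2-en-1-yl)phenol
Conditions: TBAF, THF, 0 °C → rt
Reagents that add atoms: none
Why: Fluoride-mediated desilylation of an aryl silyl ether is driven by the Si–F bond and leaves the methyl ethers and the prenyl olefin untouched.

Step 4
Reactants: 7 3,5-dimethoxy-4-(3-methylbut-2-en-1-yl)phenol
Product: 8 1,3-dimethoxy-5-(methoxymethoxy)-2-(3-methylbut-2-en-1-yl)benzene
Conditions: MOMCl, iPr2NEt, CH2Cl2, 0 °C → rt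
Reagents that add atoms: chloromethyl methyl ether, COCCl
Why: O-Alkylation of the phenol with MOMCl under amine base (Williamson-type etherification) installs a group that both directs the next metalation and masks the future ring oxygen O1 in acid-labile form.

Step 5
Reactants: 8 1,3-dimethoxy-5-(methoxymethoxy)-2-(3-methylbut-2-en-1-yl)benzene
Product: 10 2-iodo-3,5-dimethoxy-1-(methoxymethoxy)-4-(3-methylbut-2-en-1-yl)benzene, via aryllithium 9 (not isolated)
Conditions: n-BuLi, THF, 0 °C; then I2, THF, −78 °C → rt
Reagents that add atoms: iodine, II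
Why: Directed ortho-metalation by the strongly coordinating OMOM group, reinforced by the neighbouring methoxy group, should deprotonate one of the two symmetry-equivalent ring positions faster than the benzylic CH2 of the prenyl group, and iodinolysis of the aryllithium places the halogen on the carbon that becomes C4a.

Step 6
Reactants: 11 2,4,5-trimethoxybenzyl alcohol
Product: 12 1-(chloromethyl)-2,4,5-trimethoxybenzene
Conditions: SOCl2, CH2Cl2, 0 °C → rt; crude chloride used at once
Reagents that add atoms: thionyl chloride, O=S(Cl)Cl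
Why: Deoxychlorination of an electron-rich benzylic alcohol through its chlorosulfite is fast at low temperature, and immediate use avoids self-alkylation of the labile chloride.

Step 7
Reactants: 12 1-(chloromethyl)-2,4,5-trimethoxybenzene
Product: 13 (2,4,5-trimethoxybenzyl)zinc chloride (LiCl complex, THF solution)
Conditions: Zn dust (activated with BrCH2CH2Br and Me3SiCl), LiCl, THF, 25 °C
Reagents that add atoms: zinc, [Zn]
Why: LiCl-promoted direct insertion of zinc into a benzylic C–Cl bond is a known preparation of benzylic zinc chlorides and should give little Wurtz homocoupling with an electron-rich benzyl chloride.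

Step 8
Reactants: 10 2-iodo-3,5-dimethoxy-1-(methoxymethoxy)-4-(3-methylbut-2-en-1-yl)benzene; 13 (2,4,5-trimethoxybenzyl)zinc chloride; 14 carbon monoxide
Product: 15 1-[2,4-dimethoxy-6-(methoxymethoxy)-3-(3-methylbut-2-en-1-yl)phenyl]-2-(2,4,5-trimethoxyphenyl)ethan-1-one
Conditions: Pd(PPh3)4 (5 mol %), CO (3 bar), THF, 45 °C; 13 added over 2 h
Reagents that add atoms: none
Why: Oxidative addition of the C–I bond of 10 to zerovalent palladium gives an arylpalladium iodide, CO inserts to the aroyl complex, the benzyl group is transferred from zinc and reductive elimination releases ketone 15, so that C4a–C4 and C4–C3 are both made and C4 is the carbon of CO. The closest known reaction type is the palladium-catalysed carbonylative Negishi ketone synthesis from aryl iodides, CO and alkyl- or benzylzinc halides. No ring is closed and no stereocentre is formed. The selectivity needed is acyl transfer over direct aryl–benzyl coupling: the two ortho alkoxy groups crowd the arylpalladium centre and slow its transmetalation, CO is kept in excess under pressure and 13 is added slowly, so that insertion should come first and move palladium one atom away from the crowded ring. The site of acylation is fixed by the iodide, so no Friedel–Crafts acylation has to be run beside the acid-sensitive prenyl group and MOM ether. The weakly basic zinc reagent should leave the MOM ether, the prenyl olefin and the enolisable product ketone untouched.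

Step 9
Reactants: 15 1-[2,4-dimethoxy-6-(methoxymethoxy)-3-(3-methylbut-2-en-1-yl)phenyl]-2-(2,4,5-trimethoxyphenyl)ethan-1-one
Product: 16 1-[6-hydroxy-2,4-dimethoxy-3-(3-methylbut-2-en-1-yl)phenyl]-2-(2,4,5-trimethoxyphenyl)ethan-1-one
Conditions: 3 M aq. HCl, MeOH–THF, 40 °C
Reagents that add atoms: none
Why: Acid-catalysed acetal cleavage of a MOM ether ortho to a ketone is mild, and the prenyl group, flanked by two methyl ethers, has no free ortho hydroxyl with which to cyclise under acid.

Step 10
Reactants: 16 1-[6-hydroxy-2,4-dimethoxy-3-(3-methylbut-2-en-1-yl)phenyl]-2-(2,4,5-trimethoxyphenyl)ethan-1-one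
Product: 18 5,7-dimethoxy-6-(3-methylbut-2-en-1-yl)-3-(2,4,5-trimethoxyphenyl)-4H-chromen-4-one, via enaminone 17 (not isolated)
Conditions: Me2NCH(OMe)2, toluene, 100 °C
Reagents that add atoms: N,N-dimethylformamide dimethyl acetal, COC(OC)N(C)C
Why: Condensation of the active methylene with the amide acetal gives an enaminone whose β-carbon (the future C2) is attacked by the phenol in a 6-endo conjugate addition with loss of dimethylamine, the standard enaminone isoflavone synthesis that forms ring C.

Step 11
Reactants: 18 5,7-dimethoxy-6-(3-methylbut-2-en-1-yl)-3-(2,4,5-trimethoxyphenyl)-4H-chromen-4-one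
Product: 20 5-hydroxy-7-methoxy-6-(3-methylbut-2-en-1-yl)-3-(2,4,5-trimethoxyphenyl)-4H-chromen-4-one, via aryloxydichloroborane 19 (not isolated)
Conditions: BCl3 (1 M in CH2Cl2), CH2Cl2, −78 → −20 °C; then ice-water, 0 °C
Reagents that add atoms: none
Why: Chelation-controlled ether cleavage, in which BCl3 bridges the C4 carbonyl and the peri 5-methoxy oxygen in a six-membered chelate so that chloride removes only that methyl group, while low temperature and a fast cold quench should protect the prenyl olefin from acid-induced cyclisation onto the freed 5-hydroxyl.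

**Compound list**

1 | 3,5-dimethoxyphenol | COc1cc(O)cc(OC)c1 | starting material
2 | (3,5-dimethoxyphenoxy)tri(propan-2-yl)silane | COc1cc(OC)cc(O[Si](C(C)C)(C(C)C)C(C)C)c1 | intermediate
3 | prenyl bromide (1-bromo-3-methylbut-2-ene) | CC(C)=CCBr | starting material
4 | [2,6-dimethoxy-4-(triisopropylsilyloxy)phenyl]lithium (step 2, not isolated) | [Li]c1c(OC)cc(O[Si](C(C)C)(C(C)C)C(C)C)cc1OC | intermediate
5 | [2,6-dimethoxy-4-(triisopropylsilyloxy)phenyl]copper (step 2, not isolated) | [Cu]c1c(OC)cc(O[Si](C(C)C)(C(C)C)C(C)C)cc1OC | intermediate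
6 | [3,5-dimethoxy-4-(3-methylbut-2-en-1-yl)phenoxy]tri(propan-2-yl)silane | COc1cc(O[Si](C(C)C)(C(C)C)C(C)C)cc(OC)c1CC=C(C)C | intermediate
7 | 3,5-dimethoxy-4-(3-methylbut-2-en-1-yl)phenol | COc1cc(O)cc(OC)c1CC=C(C)C | intermediate
8 | 1,3-dimethoxy-5-(methoxymethoxy)-2-(3-methylbut-2-en-1-yl)benzene | COCOc1cc(OC)c(CC=C(C)C)c(OC)c1 | intermediate
9 | [2,4-dimethoxy-6-(methoxymethoxy)-3-(3-methylbut-2-en-1-yl)phenyl]lithium (step 5, not isolated) | COCOc1cc(OC)c(CC=C(C)C)c(OC)c1[Li] | intermediate
10 | 2-iodo-3,5-dimethoxy-1-(methoxymethoxy)-4-(3-methylbut-2-en-1-yl)benzene | COCOc1cc(OC)c(CC=C(C)C)c(OC)c1I | intermediate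
11 | 2,4,5-trimethoxybenzyl alcohol | COc1cc(OC)c(CO)cc1OC | starting material
12 | 1-(chloromethyl)-2,4,5-trimethoxybenzene | COc1cc(OC)c(CCl)cc1OC | intermediate
13 | (2,4,5-trimethoxybenzyl)zinc chloride | COc1cc(OC)c(C[Zn]Cl)cc1OC | intermediate
14 | carbon monoxide | [C-]#[O+] | starting material
15 | 1-[2,4-dimethoxy-6-(methoxymethoxy)-3-(3-methylbut-2-en-1-yl)phenyl]-2-(2,4,5-trimethoxyphenyl)ethan-1-one | COCOc1cc(OC)c(CC=C(C)C)c(OC)c1C(=O)Cc1cc(OC)c(OC)cc1OC | intermediate
16 | 1-[6-hydroxy-2,4-dimethoxy-3-(3-methylbut-2-en-1-yl)phenyl]-2-(2,4,5-trimethoxyphenyl)ethan-1-one | COc1cc(O)c(C(=O)Cc2cc(OC)c(OC)cc2OC)c(OC)c1CC=C(C)C | intermediate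
17 | 3-(dimethylamino)-1-[6-hydroxy-2,4-dimethoxy-3-(3-methylbut-2-en-1-yl)phenyl]-2-(2,4,5-trimethoxyphenyl)prop-2-en-1-one (step 10, not isolated, olefin geometry not fixed) | CN(C)C=C(C(=O)c1c(O)cc(OC)c(CC=C(C)C)c1OC)c1cc(OC)c(OC)cc1OC | intermediate
18 | 5,7-dimethoxy-6-(3-methylbut-2-en-1-yl)-3-(2,4,5-trimethoxyphenyl)-4H-chromen-4-one | COc1cc(OC)c(-c2coc3cc(OC)c(CC=C(C)C)c(OC)c3c2=O)cc1OC | intermediate
19 | 5-(dichloroboryloxy)-7-methoxy-6-(3-methylbut-2-en-1-yl)-3-(2,4,5-trimethoxyphenyl)-4H-chromen-4-one (step 11, not isolated) | COc1cc(OC)c(-c2coc3cc(OC)c(CC=C(C)C)c(OB(Cl)Cl)c3c2=O)cc1OC | intermediate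
20 | 5-hydroxy-7-methoxy-6-(3-methylbut-2-en-1-yl)-3-(2,4,5-trimethoxyphenyl)-4H-chromen-4-one | COc1cc(OC)c(-c2coc3cc(OC)c(CC=C(C)C)c(O)c3c2=O)cc1OC | target

**Step count**

Total steps: 11. Longest linear sequence: 9 steps (steps 1–5 and 8–11, from 1); the zinc reagent branch is 2 steps (steps 6–7).

**Steps most likely to fail**

1. Step 8. The crowded, electron-rich C–I bond may add only slowly to zerovalent palladium that is partly saturated with CO. Direct aryl–benzyl coupling, or protonation and homocoupling of the zinc reagent, may then consume the partners before acyl transfer.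
Fallback: this sets out from 8 and takes the carbonyl carbon from DMF instead of CO, making the two bonds in separate operations. Lithiation of 8 as in step 5 (n-BuLi, THF, 0 °C, via aryllithium 9) and quenching with DMF should give 2,4-dimethoxy-6-(methoxymethoxy)-3-(3-methylbut-2-en-1-yl)benzaldehyde F1. Uncatalysed addition of benzylzinc chloride 13 to F1 (THF, rt) should give racemic 1-[2,4-dimethoxy-6-(methoxymethoxy)-3-(3-methylbut-2-en-1-yl)phenyl]-2-(2,4,5-trimethoxyphenyl)ethanol F2. Oxidation with Dess–Martin periodinane (NaHCO3, CH2Cl2, rt) returns to the route at ketone 15.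

2. Step 11. Acid generated during the BCl3 treatment or its quench may add the newly freed 5-hydroxyl across the neighbouring trisubstituted prenyl olefin (2,2-dimethylchroman formation) or add HCl to that olefin.
Fallback: this sets out from 2 and carries an allyl group, which is far less readily protonated, in place of prenyl until after the demethylation; it comes back to the route at target 20.
- Lithiation and copper transmetalation of 2 as in step 2 (via 4 and 5), then allyl bromide, should give [3,5-dimethoxy-4-(prop-2-en-1-yl)phenoxy]tri(propan-2-yl)silane F3.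
- TBAF should give 3,5-dimethoxy-4-(prop-2-en-1-yl)phenol F4.
- MOMCl/iPr2NEt should give 1,3-dimethoxy-5-(methoxymethoxy)-2-(prop-2-en-1-yl)benzene F5.
- n-BuLi generates the allyl-series aryllithium F6, and I2 then gives 2-iodo-3,5-dimethoxy-1-(methoxymethoxy)-4-(prop-2-en-1-yl)benzene F7.
- Carbonylative coupling of F7 with 13 and 14 under the conditions of step 8 should give the MOM-protected allyl deoxybenzoin F8.
- HCl/MeOH should give the hydroxy allyl deoxybenzoin F9.
- DMF dimethyl acetal, through the allyl-series enaminone F10, should give 6-allyl-5,7-dimethoxy-3-(2,4,5-trimethoxyphenyl)-4H-chromen-4-one F11.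
- BCl3, through the allyl-series aryloxydichloroborane F12, should give 6-allyl-5-hydroxy-7-methoxy-3-(2,4,5-trimethoxyphenyl)-4H-chromen-4-one F13.
- Olefin cross-metathesis of F13 with excess 2-methyl-2-butene (second-generation Grubbs catalyst (H2IMes)(PCy3)Cl2Ru=CHPh, CH2Cl2, 40 °C) converts allyl into prenyl under neutral conditions and gives 20.

3. Step 5. n-BuLi may deprotonate the benzylic, allylic CH2 of the prenyl group (flanked by two methoxy groups) in competition with the ring position, or lithiation may stay incomplete, so that the iodine quench gives mixtures.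
Fallback: this sets out from phenol 7 and replaces metalation by electrophilic aromatic substitution. N-Iodosuccinimide (CH2Cl2–MeCN, −20 °C, 1 equiv) should iodinate one of the two equivalent positions ortho to the free hydroxyl, the only open ring positions, to give 2-iodo-3,5-dimethoxy-4-(3-methylbut-2-en-1-yl)phenol F14. MOM protection of F14 (MOMCl, iPr2NEt, CH2Cl2) returns to the route at iodide 10.

**Further compounds**

F1 | step 8 | 2,4-dimethoxy-6-(methoxymethoxy)-3-(3-methylbut-2-en-1-yl)benzaldehyde | COCOc1cc(OC)c(CC=C(C)C)c(OC)c1C=O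
F2 | step 8 | 1-[2,4-dimethoxy-6-(methoxymethoxy)-3-(3-methylbut-2-en-1-yl)phenyl]-2-(2,4,5-trimethoxyphenyl)ethanol (racemic) | COCOc1cc(OC)c(CC=C(C)C)c(OC)c1C(O)Cc1cc(OC)c(OC)cc1OC
F3 | step 11 | [3,5-dimethoxy-4-(prop-2-en-1-yl)phenoxy]tri(propan-2-yl)silane | C=CCc1c(OC)cc(O[Si](C(C)C)(C(C)C)C(C)C)cc1OC
F4 | step 11 | 3,5-dimethoxy-4-(prop-2-en-1-yl)phenol | C=CCc1c(OC)cc(O)cc1OC
F5 | step 11 | 1,3-dimethoxy-5-(methoxymethoxy)-2-(prop-2-en-1-yl)benzene | C=CCc1c(OC)cc(OCOC)cc1OC
F6 | step 11 | [2,4-dimethoxy-6-(methoxymethoxy)-3-(prop-2-en-1-yl)phenyl]lithium (not isolated) | [Li]c1c(OCOC)cc(OC)c(CC=C)c1OC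
F7 | step 11 | 2-iodo-3,5-dimethoxy-1-(methoxymethoxy)-4-(prop-2-en-1-yl)benzene | COCOc1cc(OC)c(CC=C)c(OC)c1I
F8 | step 11 | 1-[2,4-dimethoxy-6-(methoxymethoxy)-3-(prop-2-en-1-yl)phenyl]-2-(2,4,5-trimethoxyphenyl)ethan-1-one | COCOc1cc(OC)c(CC=C)c(OC)c1C(=O)Cc1cc(OC)c(OC)cc1OC
F9 | step 11 | 1-[6-hydroxy-2,4-dimethoxy-3-(prop-2-en-1-yl)phenyl]-2-(2,4,5-trimethoxyphenyl)ethan-1-one | COc1cc(O)c(C(=O)Cc2cc(OC)c(OC)cc2OC)c(OC)c1CC=C
F10 | step 11 | 3-(dimethylamino)-1-[6-hydroxy-2,4-dimethoxy-3-(prop-2-en-1-yl)phenyl]-2-(2,4,5-trimethoxyphenyl)prop-2-en-1-one (not isolated) | CN(C)C=C(C(=O)c1c(O)cc(OC)c(CC=C)c1OC)c1cc(OC)c(OC)cc1OC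
F11 | step 11 | 5,7-dimethoxy-6-(prop-2-en-1-yl)-3-(2,4,5-trimethoxyphenyl)-4H-chromen-4-one | COc1cc(OC)c(-c2coc3cc(OC)c(CC=C)c(OC)c3c2=O)cc1OC
F12 | step 11 | 5-(dichloroboryloxy)-7-methoxy-6-(prop-2-en-1-yl)-3-(2,4,5-trimethoxyphenyl)-4H-chromen-4-one (not isolated) | COc1cc(OC)c(-c2coc3cc(OC)c(CC=C)c(OB(Cl)Cl)c3c2=O)cc1OC
F13 | step 11 | 5-hydroxy-7-methoxy-6-(prop-2-en-1-yl)-3-(2,4,5-trimethoxyphenyl)-4H-chromen-4-one | COc1cc(OC)c(-c2coc3cc(OC)c(CC=C)c(O)c3c2=O)cc1OC
F14 | step 5 | 2-iodo-3,5-dimethoxy-4-(3-methylbut-2-en-1-yl)phenol | Oc1cc(OC)c(CC=C(C)C)c(OC)c1I
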